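The numbers in the tables come from a simulation with made-up constants, and the scatter is random.

Per minute is the unit to put both clocks of this flask in: one for starting material being used, one for catalyst being lost.

in all of them: free catalyst 0.500 mM
- gamma: starting material 50.0 mM
- alpha: starting material 25.0 mM
- theta: starting material 50.0 mM; product 15.0 mM
- zeta: starting material 200 mM; time 56 min

- gamma run (time / min: [product] / mM): 2.2: 6.3; 4.3: 9.7; 8.1: 16.9; 15: 22.7; 29: 29.3; 56: 32.0
- alpha run (time / min: [product] / mM): 2.2: 2.3; 4.3: 5.1; 8.1: 6.6; 15: 11.2; 29: 13.4; 56: 16.0
- theta run (time / min: [product] / mM): 2.2: 20.0; 4.3: 24.7; 8.1: 32.6; 15: 37.9; 29: 42.7; 56: 46.4

(readings scatter by 0.8 mM)

- Overall: starting material -> product, with free catalyst as catalyst.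
- Constant volume, constant temperature.
- Bound and free are read together.
- An order is taken over about fifteen percent of the charge, up and down.

- the power of [starting material] that the first rate follows, about the charge of the gamma run; measure it at two percent of starting material made into product (one fixed amount of product, the same in the runs compared)
- the alpha run starts with 25.0 mM less of starting material than the gamma run, and with no product. Compared where both hold the same amount of starting material, once fifteen percent of what the alpha run was charged with has turned into product, is the alpha run faster, slower or alike (within a tenth)?
- product in the zeta run at 56 min, as a share of the starting material charged

The first instants. Take the logarithm of charge over starting material remaining, and divide it by time. At the second reading of the gamma run this gives a first-order constant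

k = 0.0502 min⁻¹

so starting material has a time of 19.9 min. At that same reading the alpha run has turned 20.4% of its charge and the gamma run 19.4%. The first rate therefore follows about the first power of starting material, which makes this pseudo-first-order while the catalyst holds.

The middle. By 29 min the gamma run's logarithm stands at 0.882, while k predicts 1.46, so the catalyst is losing activity. Product shows no effect on this: the theta run makes 0.0314 M by its last reading and the gamma run 32.0 mM, a difference of 0.600 mM against a scatter of 0.8 mM.

The end. The logarithm levels off, and in the gamma run at the last reading

L = 1.02

This L is the reach, the logarithm of charge over what remains when the catalyst has stopped delivering. The alpha run reads 1.02 at its last reading, but that is one reading with a scatter of 0.8 mM, so I carry the reach from one charge to another as an assumption. Dividing gives the catalyst's life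

τ = L/k = 20.4 min

and the last reading stands at 2.75 lives.

My reckoning follows from this. If the reach held for the zeta run, it would turn 63.9% of its charge. The alpha run comes down to the gamma run's late level at about 3.25 min, and the gamma run holds 0.0207 M at 29 min. The difference in catalyst age gives a rate ratio

exp(age gap/τ) = 3.54

so the alpha run should be faster.

The forecast, which read “catalyst loss on a clock”, gave order 1, the alpha run faster, and 63% for the zeta run, a little under my figure.

The simulation gives order 1.1, the alpha run faster, and 74.9% for the zeta run.

    free catalyst + starting material ⇌ catalyst-substrate complex, settled at all times (6.870 M⁻¹)
    catalyst-substrate complex + starting material ⇌ doubly bound catalyst, settled at all times (42.30 M⁻¹)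
    doubly bound catalyst → product + catalyst-substrate complex (57.60 min⁻¹)
    2 starting material ⇌ idle substrate dimer, settled at all times (31.00 M⁻¹)
    free catalyst → spent catalyst (0.05784 min⁻¹)

The alpha run's rate comes out at 3.2 times the gamma run's, beside the 3.54 reckoned from the reach, and it falls to 1.0 times with the path from free catalyst to spent catalyst taken away. The zeta run's reach is 1.38, larger than the gamma run's 1.02, so at 200 mM the reach has moved. Product in the zeta run at 56 min stays below the charge through the association of starting material to idle substrate dimer together with the path from free catalyst to spent catalyst: without the association it reaches 96.4%, and without the path 94.9%.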